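**Retrosynthetic overview**
- The free acid is released last from its allyl ester by palladium-mediated deallylation.
- The trans-diaxial 6β-acetate/7α-isovalerate pair comes from a 6α-bromo-7β-acetate in one C–O bond-forming cascade. A silver-triggered acetoxonium relay shifts the acetate from C7 to C6 with inversion, and isovalerate enters at C7 with inversion. This is the key step.
- The bromo acetate comes from the 7-oxo-8-ene (α'-bromination, reduction, acetylation), which comes from the Δ8 olefin (allylic oxidation) and the 8α-alcohol (dehydration).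
- The (E)-enoate side chain comes from a methyl ketone and an allyl phosphonoacetate (Horner–Wadsworth–Emmons); the ketone comes from (−)-sclareol by oxidative cleavage.
- Rings A and B (trans-decalin, C5 and C10) are taken intact from sclareol and no carbocycle is built. The only ring formed is the transient dioxolanylium on ring B.

Assumption: labdane numbering, α = face opposite the C10 methyl; the target is read as (13E)-6β-acetoxy-7α-(3-methylbutanoyloxy)labda-8,13-dien-15-oic acid of the normal labdane series (5α-H, 10β-CH3), the series of (−)-sclareol.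

**Route**

Step 1
Reactants: 1 (−)-sclareol [(13R)-labd-14-ene-8α,13-diol]
Product: 2 8α-hydroxy-14,15-dinorlabdan-13-one
Conditions: KMnO4, acetone/H2O, 0 °C → rt
Reagents that add atoms: none
Why: Permanganate oxidative cleavage degrades the vinyl carbinol (C14 and C15 are lost, the C13 hydroxyl oxygen becomes the ketone oxygen) while the saturated decalin and its stereocentres C5, C8, C9 and C10 are untouched.

Step 2
Reactants: 2 8α-hydroxy-14,15-dinorlabdan-13-one; 3 allyl diethylphosphonoacetate
Product: 4 allyl (13E)-8α-hydroxylabd-13-en-15-oate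
Conditions: NaH (2.5 equiv), 3 (2.5 equiv), THF, 0 °C → reflux; minor Z isomer removed on silica
Reagents that add atoms: none
Why: Horner–Wadsworth–Emmons olefination of the methyl ketone puts the ester trans to the larger C12 chain (E expected to be major, about 5:1), the extra base holding the tertiary 8-OH as its alkoxide.

Step 3
Reactants: 4 allyl (13E)-8α-hydroxylabd-13-en-15-oate
Product: 5 allyl (13E)-labda-8,13-dien-15-oate
Conditions: PPh3, I2, CH2Cl2, rt, dark
Reagents that add atoms: none
Why: Dehydration of the tertiary alcohol through its oxyphosphonium salt, with the HI formed equilibrating the olefin isomers towards the tetrasubstituted Zaitsev Δ8(9) alkene (E1 elimination); the C8 and C9 stereocentres are not present in the target.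

Step 4
Reactants: 5 allyl (13E)-labda-8,13-dien-15-oate
Product: 6 allyl (13E)-7-oxolabda-8,13-dien-15-oate
Conditions: CrO3, 3,5-dimethylpyrazole, CH2Cl2, −20 °C
Reagents that add atoms: chromium trioxide O=[Cr](=O)=O
Why: Allylic oxidation by hexavalent chromium takes the ring methylene C7, whose axial hydrogen is aligned with the π bond, in preference to the neopentyl-like C11 and the primary C17, giving the conjugated enone.

Step 5
Reactants: 6 allyl (13E)-7-oxolabda-8,13-dien-15-oate
Product: 8 allyl (13E)-6α-bromo-7-oxolabda-8,13-dien-15-oate, via lithium dienolate 7 (not isolated)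
Conditions: LiN(SiMe3)2 (1.1 equiv), THF, −78 °C; then NBS, −78 °C
Reagents that add atoms: N-bromosuccinimide O=C1CCC(=O)N1Br; LiN(SiMe3)2 [Li]N([Si](C)(C)C)[Si](C)(C)C (lithium in 7 only)
Why: Kinetic α'-deprotonation (C8 carries no hydrogen and the enoate γ-hydrogens are far less acidic) gives the cross-conjugated enolate, which is brominated at C6 from the α face because the β face is blocked by the syn-axial C10 and C4β methyl groups (enolate α-halogenation, 6α-Br equatorial and also the thermodynamic epimer).

Step 6
Reactants: 8 allyl (13E)-6α-bromo-7-oxolabda-8,13-dien-15-oate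
Product: 9 allyl (13E)-6α-bromo-7β-hydroxylabda-8,13-dien-15-oate
Conditions: NaBH4, CeCl3·7H2O, MeOH/THF, −40 °C
Reagents that add atoms: none
Why: Luche 1,2-reduction with axial hydride delivery from the α face (the β face is shielded by the C10 methyl) sets the equatorial 7β-alcohol trans to bromine, as in the reduction of equatorial α-bromo cyclohexanones.

Step 7
Reactants: 9 allyl (13E)-6α-bromo-7β-hydroxylabda-8,13-dien-15-oate
Product: 10 allyl (13E)-7β-acetoxy-6α-bromolabda-8,13-dien-15-oate
Conditions: Ac2O, pyridine, DMAP (cat.), CH2Cl2, 0 °C → rt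
Reagents that add atoms: acetic anhydride CC(=O)OC(C)=O
Why: DMAP-catalysed acylation of an unhindered equatorial allylic alcohol under conditions too weakly basic to close the bromohydrin, with no stereocentre touched.

Step 8
Reactants: 10 allyl (13E)-7β-acetoxy-6α-bromolabda-8,13-dien-15-oate
Product: 12 allyl (13E)-6β-acetoxy-7α-(3-methylbutanoyloxy)labda-8,13-dien-15-oate, via acetoxonium ion 11 (not isolated)
Conditions: Ag2O (1.5 equiv), Me2CHCH2CO2H (6 equiv), 4 Å MS, PhMe, rt, 1 h, dark; then 10, 80 °C
Reagents that add atoms: isovaleric acid CC(C)CC(=O)O (acting as silver isovalerate CC(C)CC(=O)[O-].[Ag+] made in the flask)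
Why: Proposed new method: monovalent silver pulls the 6α-bromide while the carbonyl oxygen of the trans 7β-acetate closes onto C6 from the β face (ring B, a cyclohexene, can reach the boat in which C6–Br and C7–OAc are antiperiplanar), giving the cis-fused 6β,7β-acetoxonium ion 11 with inversion at C6, and isovalerate then opens 11 by SN2 (or via the allyl cation, whose β face stays covered by the 6β-acetate) at the allylic C7 from the open α face with inversion, so that acetate ends on C6β and isovalerate on C7α in a trans-diaxial array; the closest known reaction type is the Prévost reaction and the silver-assisted solvolysis of trans-2-acetoxycycloalkyl halides through acyloxonium ions, in which the same carboxylate is delivered twice, whereas capture by a second, different carboxylate with allylic regiocontrol on a ring-fused substrate has not been shown.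

Step 9
Reactants: 12 allyl (13E)-6β-acetoxy-7α-(3-methylbutanoyloxy)labda-8,13-dien-15-oate
Product: 13 (13E)-6β-acetoxy-7α-(3-methylbutanoyloxy)labda-8,13-dien-15-oic acid
Conditions: Pd(PPh3)4 (5 mol %), morpholine (5 equiv), THF, rt; aq. KHSO4 work-up
Reagents that add atoms: none
Why: Tsuji–Trost deallylation, in which zerovalent palladium ionises only the unhindered allyl ester (the C7 allylic isovalerate sits on a tetrasubstituted alkene that cannot bind the metal) and morpholine traps the allyl group under neutral conditions that leave both secondary esters and all stereocentres alone.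

**Compound list**
1 | (−)-sclareol, (13R)-labd-14-ene-8α,13-diol | C1C[C@@](C)(O)[C@H](CC[C@@](C)(O)C=C)[C@@]2(C)CCCC(C)(C)[C@H]12 | starting material
2 | 8α-hydroxy-14,15-dinorlabdan-13-one | C1C[C@@](C)(O)[C@H](CCC(C)=O)[C@@]2(C)CCCC(C)(C)[C@H]12 | intermediate
3 | allyl diethylphosphonoacetate | CCOP(=O)(OCC)CC(=O)OCC=C | starting material
4 | allyl (13E)-8α-hydroxylabd-13-en-15-oate | C1C[C@@](C)(O)[C@H](CC/C(C)=C/C(=O)OCC=C)[C@@]2(C)CCCC(C)(C)[C@H]12 | intermediate
5 | allyl (13E)-labda-8,13-dien-15-oate | C1CC(C)=C(CC/C(C)=C/C(=O)OCC=C)[C@@]2(C)CCCC(C)(C)[C@H]12 | intermediate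
6 | allyl (13E)-7-oxolabda-8,13-dien-15-oate | C1C(=O)C(C)=C(CC/C(C)=C/C(=O)OCC=C)[C@@]2(C)CCCC(C)(C)[C@H]12 | intermediate
7 | lithium dienolate of 6 (lithium 6,8-dien-7-olate, formed in the flask) | C1=C(O[Li])C(C)=C(CC/C(C)=C/C(=O)OCC=C)[C@@]2(C)CCCC(C)(C)[C@H]12 | intermediate
8 | allyl (13E)-6α-bromo-7-oxolabda-8,13-dien-15-oate | Br[C@H]1C(=O)C(C)=C(CC/C(C)=C/C(=O)OCC=C)[C@@]2(C)CCCC(C)(C)[C@H]12 | intermediate
9 | allyl (13E)-6α-bromo-7β-hydroxylabda-8,13-dien-15-oate | Br[C@H]1[C@H](O)C(C)=C(CC/C(C)=C/C(=O)OCC=C)[C@@]2(C)CCCC(C)(C)[C@H]12 | intermediate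
10 | allyl (13E)-7β-acetoxy-6α-bromolabda-8,13-dien-15-oate | Br[C@H]1[C@H](OC(C)=O)C(C)=C(CC/C(C)=C/C(=O)OCC=C)[C@@]2(C)CCCC(C)(C)[C@H]12 | intermediate
11 | 6β,7β-acetoxonium ion (cis-fused 2-methyl-1,3-dioxolan-2-ylium on ring B, isovalerate counter-ion, formed in the flask) | CC1=[O+][C@@H]2[C@H](O1)C(C)=C(CC/C(C)=C/C(=O)OCC=C)[C@@]3(C)CCCC(C)(C)[C@H]23.CC(C)CC(=O)[O-] | intermediate
12 | allyl (13E)-6β-acetoxy-7α-(3-methylbutanoyloxy)labda-8,13-dien-15-oate | CC(=O)O[C@@H]1[C@@H](OC(=O)CC(C)C)C(C)=C(CC/C(C)=C/C(=O)OCC=C)[C@@]2(C)CCCC(C)(C)[C@H]12 | intermediate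
13 | (13E)-6β-acetoxy-7α-(3-methylbutanoyloxy)labda-8,13-dien-15-oic acid | CC(=O)O[C@@H]1[C@@H](OC(=O)CC(C)C)C(C)=C(CC/C(C)=C/C(=O)O)[C@@]2(C)CCCC(C)(C)[C@H]12 | target

**Step count**
Total steps: 9. Longest linear sequence: 9 (1 → 13).

**Three steps most likely to fail**

Step 8 (the proposed cross-carboxylate acetoxonium relay). The diequatorial bromo acetate may ionise slowly. The allyl cation may lose a proton to a dienyl acetate. Traces of water would divert 11 to the cis hydroxy acetate. Opening at C6 would return a diequatorial diester. The fallback uses known chemistry, sets out from 9 and comes back at 12. NaH in THF (0 °C → rt) closes the trans bromohydrin to allyl (13E)-6β,7β-epoxylabda-8,13-dien-15-oate F1. Warm isovaleric acid (neat, 40 °C) opens this vinyl epoxide at the allylic C7 from the α face with inversion, giving allyl (13E)-6β-hydroxy-7α-(3-methylbutanoyloxy)labda-8,13-dien-15-oate F2. Ac2O, DMAP and Et3N at 40 °C then acetylate the hindered axial 6β-OH to 12; the trans-diaxial geometry prevents acyl migration.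

Step 3 (regiochemistry of the dehydration, Δ8(9) against Δ7 and Δ8(17), which also governs the site of oxidation in step 4). The fallback sets out from 4 and comes back at 6, so it needs neither olefin 5 nor the chromium oxidation. SOCl2 in pyridine at 0 °C gives the kinetic exocyclic olefin allyl (13E)-labda-8(17),13-dien-15-oate F3, because the equatorial 8α-OH has no antiperiplanar ring hydrogen. Catalytic SeO2 with t-BuOOH in CH2Cl2 hydroxylates it at C7 from the α face to allyl (13E)-7α-hydroxylabda-8(17),13-dien-15-oate F4. Dess–Martin periodinane gives allyl (13E)-7-oxolabda-8(17),13-dien-15-oate F5. DBU in toluene moves the exocyclic double bond into conjugation inside the ring to give 6.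

Step 6 (facial selectivity of the hydride and stability of the bromohydrin; a 7α-alcohol would be cis to bromine and useless for step 8). The fallback sets out from 6 and comes back at 10, replacing steps 5 to 7. Luche reduction of 6 gives allyl (13E)-7β-hydroxylabda-8,13-dien-15-oate F6; its C7 configuration no longer matters. Burgess reagent in toluene at 50 °C eliminates towards C6 to the homoannular diene allyl (13E)-labda-6,8,13-trien-15-oate F7. NBS in AcOH with NaOAc at 0 °C then adds bromine to C6 from the open α face and acetate to the allylic C7 from the β face (anti bromoacetoxylation), giving 10.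

**Further compounds**
F1 | step 8 | allyl (13E)-6β,7β-epoxylabda-8,13-dien-15-oate | O1[C@@H]2[C@H]1C(C)=C(CC/C(C)=C/C(=O)OCC=C)[C@@]3(C)CCCC(C)(C)[C@H]23
F2 | step 8 | allyl (13E)-6β-hydroxy-7α-(3-methylbutanoyloxy)labda-8,13-dien-15-oate | O[C@@H]1[C@@H](OC(=O)CC(C)C)C(C)=C(CC/C(C)=C/C(=O)OCC=C)[C@@]2(C)CCCC(C)(C)[C@H]12
F3 | step 3 | allyl (13E)-labda-8(17),13-dien-15-oate | C1CC(=C)[C@H](CC/C(C)=C/C(=O)OCC=C)[C@@]2(C)CCCC(C)(C)[C@H]12
F4 | step 3 | allyl (13E)-7α-hydroxylabda-8(17),13-dien-15-oate | C1[C@@H](O)C(=C)[C@H](CC/C(C)=C/C(=O)OCC=C)[C@@]2(C)CCCC(C)(C)[C@H]12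
F5 | step 3 | allyl (13E)-7-oxolabda-8(17),13-dien-15-oate | C1C(=O)C(=C)[C@H](CC/C(C)=C/C(=O)OCC=C)[C@@]2(C)CCCC(C)(C)[C@H]12
F6 | step 6 | allyl (13E)-7β-hydroxylabda-8,13-dien-15-oate | C1[C@H](O)C(C)=C(CC/C(C)=C/C(=O)OCC=C)[C@@]2(C)CCCC(C)(C)[C@H]12
F7 | step 6 | allyl (13E)-labda-6,8,13-trien-15-oate | C1=CC(C)=C(CC/C(C)=C/C(=O)OCC=C)[C@@]2(C)CCCC(C)(C)[C@H]12
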